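Numbering used throughout: **1** 3-(benzyloxy)benzyl bromide; **2** its triphenylphosphonium bromide; **3** 3-hydroxy-5-methoxybenzaldehyde; **4** the ylide from 2; **5** stilbene phenol; **6** bibenzyl phenol; **7** syringaldehyde; **8** its aryl mesylate; **9** ethyl (E)-cinnamate; **10** (E)-allylic alcohol; **11** (2S,3S)-epoxy alcohol; **12** (2S,3R)-aryloxy diol; **13** its primary tosylate; **14** oxiranyl aryl ether; **15** flavan-3-ol carrying mesylate and benzyl ether; **16** flavan-3-ol carrying only the benzyl ether; **17** the target.

## Analysis of the target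

Compound 17 is a flavan-3-ol, a 3,4-dihydro-2H-chromene (rings A and C) with the 4-hydroxy-3,5-dimethoxyphenyl ring B at C2, a hydroxyl at C3 and a methoxy group at C7. At C5 a two-carbon chain ends in a 3-hydroxyphenyl ring (ring D), so rings A and D form a bibenzyl. The only stereocentres are C2 (R) and C3 (S); they are adjacent, aryl and hydroxyl are trans on ring C, and the acyclic equivalent is an anti 1-aryl-1-aryloxy-2-ol. The most sensitive bond is C2–O1, a benzylic aryl ether para to a free phenol: acid can ionise it and base can open it through the ring B quinone methide, in both cases at the cost of the C2 configuration. Two free phenols, a secondary alcohol and three electron-rich arenes also rule out oxidants and strong electrophiles late in the route. The difficulty is twofold: ring A is 1,2,3,5-tetrasubstituted and C4 must be attached at C4a (between C8a and the chain-bearing C5) and not at C8, and the absolute configuration must be introduced with no resident chirality. The strategy rests on C4: it is a plain methylene, the only ring C atom without a heteroatom or a stereocentre, and it joins the C3 carbinol to C4a, which is ortho to O1 and para to the C7 methoxy group. That is the pattern left when an arene opens a terminal epoxide tethered through oxygen, so C3–C4 maps onto an oxirane and C4–C4a onto a Friedel–Crafts bond.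

## Retrosynthetic reasoning

**17 to 16 to 15 (unmasking).** The ring D phenol is carried as a benzyl ether and freed from 16 by hydrogenolysis as the last, neutral operation. The ring B phenol is carried as a methanesulfonate in 15, because the steps before it need an electron-poor ring B. It is removed with a cold amide base in an aprotic solvent and not with hot alkali in an alcohol. Once the phenoxide para to C2 is free, warm base can push open the C2–O1 bond and scramble C2, and an alcohol solvent could trap the opened form.

**15 to 14 (C4–C4a).** The cut is placed at C4–C4a because C4 carries neither a heteroatom nor a stereocentre. Both stereocentres and both C–O bonds then stay in an acyclic piece where SN2 chemistry can set them. The forward reaction must join the arene to the terminal carbon of an oxirane, choosing that carbon over the internal one and C4a over C8. It closes ring C and unveils the C3 hydroxyl in one operation, and it creates no stereocentre, so the configuration of 14 is simply carried over.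

**14 to 12 through 13 (oxirane).** The oxirane is the internal ether of the terminal 1,2-diol 12. Activating the primary hydroxyl (13) and closing with the secondary alkoxide leaves the secondary C–O bond intact, so the carbinol configuration of 12 becomes that of the oxirane in 14.

**12 to 11 and 6 (benzylic C–O bond, the future O1–C2).** Cutting the aryl ether at the benzylic carbon divides the molecule into two halves of similar size. Phenol 6 is the nucleophile and the benzylic carbon of the 2,3-epoxy alcohol 11 the electrophile. The forward reaction has to attack only the benzylic carbon and with clean inversion; the electron-poor sulfonylated ring suppresses an ionising pathway that would erode the configuration. A trans epoxide opened with inversion gives the anti ether-alcohol, which is exactly the 2,3-trans relationship of 17.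

**11 to 10, 9, 8 and 7 (source of chirality).** Both stereocentres come from one ligand-controlled asymmetric epoxidation of the (E)-allylic alcohol 10. Alcohol 10 is reached from aldehyde 8 by a two-carbon olefination to ester 9 and hydride reduction. The sulfonate is put on syringaldehyde 7 first, so that every later intermediate carries a deactivated ring B and the benzylic epoxide of 11 is stable.

**6 to 5, then 2 and 3, and 2 to 1 (bibenzyl).** The CH2–CH2 link is made as an alkene by olefination of aldehyde 3 with the ylide 4 from phosphonium salt 2, itself from bromide 1. The alkene 5 is then saturated by a metal-free hydrogen transfer that leaves the benzyl ether in place. Aldehyde 3 already holds the 1,3,5 pattern of ring A (O1, C7 methoxy, C5 chain), so only the fourth substituent, C4, remains for the key step.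

## Alternatives that were turned down

**Alternative 1:** Here ring A is made, not bought. The disconnection is the C4a–C5 bond of ring A together with its aromatisation. The diketo-dioxinone A2 would be folded by base and then acid, its dioxinone α-carbon attacking the distal ketone. After dehydration and enolisation this gives the resorcylate acetonide A1, with the arylethyl chain at C5, a free hydroxyl at C7, O1 inside the acetonide and the future C4 as a carboxyl carbon. In its favour, the substitution pattern of ring A is written into the chain, so no choice between C4a and C8 ever arises. On that point it is stronger than the chosen route, whose key step must make this choice. Against it, the key step creates no stereocentre and none of ring C. From A1 one must still methylate O7, take the carboxyl carbon down to a methylene and build C2 and C3 with both configurations and ring B, and A2 itself needs several acylation steps. The work that defines 17 is postponed and the sequence would be markedly longer. The chosen route buys ring A with three substituents in place (aldehyde 3) and spends its key step on ring C, at the price of one regiochemical question.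

**Alternative 2:** The cut runs across ring C at C3–C4 and O1–C2. The salicyl alcohol A4 would release the ortho-quinone methide A6, which adds to the (E)-styrylboronate A5 under a chiral phosphoric acid to give the trans-2-aryl-3-boryl chroman A3. A3 is (2S,3S) by the sequence rules but spatially as in 17, because boron lowers the rank of C3 below the aryl group. Oxidation of the C–B bond with retention and debenzylation would finish the synthesis. In its favour, it is the most convergent plan: two bonds and both stereocentres arise in one step, the trans relationship follows from the alkene geometry, and the ring B phenol needs no protection. In step count it is clearly ahead of the chosen route. Against it, A6 has an unsubstituted methide carbon and both new stereocentres lie on A5, whose only hydrogen-bond donor is a phenol remote from the alkene. There is no evident handle by which the acid could tell the enantiotopic faces apart. The addition is also likely to be stepwise through a para-hydroxybenzyl cation, which allows bond rotation and capture by other nucleophiles. A4 in turn requires an ortho-hydroxymethylation of phenol 6 that faces the same C4a/C8 choice. The absolute configuration would rest on an untested catalyst–substrate match. The chosen route takes it from an asymmetric epoxidation of an allylic alcohol and passes it on through one SN2 inversion.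

**Alternative 3:** The bond cut is O1–C8a. The carbinol A8, with an aryl triflate on ring A and the C3 oxygen silylated, would be closed with Pd(OAc)2, a bulky biarylphosphine and Cs2CO3 to the protected flavan-3-ol A7. The C2–O bond is not touched, so C2 is retained. In its favour, the closure has no regiochemical choice and is not acidic. Ring B can therefore be a simple benzyl ether and all benzyl groups fall in one final hydrogenolysis. On the safety of C2 during ring closure and on the end-game it is stronger than the chosen route. Against it, the C4–C4a bond, the one the chosen key step forms, must be made earlier on a ring A unit that also needs the triflate at C8a, so the ortho-functionalisation problem is moved, not removed. Retention demands the anti arrangement of the two oxygens in A8, which syn-dihydroxylation of an E-alkene does not deliver, so an inversion or another construction is required, and the two secondary hydroxyls must be told apart. The palladium alkoxide of a secondary benzylic alcohol also has a β-hydrogen, so oxidation to the ketone with reduction of the triflate competes with C–O bond formation. A8 would take several more steps to reach than 14, which comes from two aldehydes through an epoxy alcohol and a phenol.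

Key step: step 10

Assumption: the facial selectivity known for (E)-3-arylallyl alcohols in the tartrate-controlled epoxidation (L-(+)-tartrate gives the (2S,3S)-epoxy alcohol) is taken to hold for 10; stilbene 5 is carried on as a mixture of alkene isomers.

## Route

Step 1
Reactants: 1 3-(benzyloxy)benzyl bromide
Product: 2 [3-(benzyloxy)benzyl]triphenylphosphonium bromide
Conditions: PPh3, toluene, 110 °C
Reagents that add atoms: triphenylphosphine, c1ccc(cc1)P(c1ccccc1)c1ccccc1
Why: SN2 quaternisation of a phosphine by a benzylic bromide; the salt should crystallise from the hot solvent.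

Step 2
Reactants: 2 [3-(benzyloxy)benzyl]triphenylphosphonium bromide; 3 3-hydroxy-5-methoxybenzaldehyde
Product: 5 3-[2-(3-benzyloxyphenyl)ethenyl]-5-methoxyphenol as an E/Z mixture, via phosphonium ylide 4 (not isolated)
Conditions: KOtBu (2.3 equiv), THF, 0 → 25 °C
Reagents that add atoms: none
Why: Wittig olefination; the second equivalent of base turns the phenol into its phenoxide, which sits meta to the formyl group and so does not deactivate it by conjugation. The alkene geometry is irrelevant because the double bond is reduced in the next step.

Step 3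
Reactants: 5 3-[2-(3-benzyloxyphenyl)ethenyl]-5-methoxyphenol (E/Z mixture)
Product: 6 3-[2-(3-benzyloxyphenyl)ethyl]-5-methoxyphenol
Conditions: TsNHNH2, NaOAc, DME/H2O, 85 °C
Reagents that add atoms: none
Why: Diimide reduction; diimide formed from the sulfonyl hydrazide transfers two hydrogens to the stilbene C=C bond in a concerted step and, unlike hydrogenation over palladium, does not cleave the benzyl ether. Both alkene isomers converge on the bibenzyl.

Step 4
Reactants: 7 syringaldehyde
Product: 8 4-formyl-2,6-dimethoxyphenyl methanesulfonate
Conditions: MsCl, Et3N, CH2Cl2, 0 °C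
Reagents that add atoms: methanesulfonyl chloride, CS(=O)(=O)Cl
Why: Sulfonylation of a phenol; the mesylate turns the electron-rich syringyl ring into an electron-poor one for all later Lewis acid and acid steps.

Step 5
Reactants: 8 4-formyl-2,6-dimethoxyphenyl methanesulfonate
Product: 9 ethyl (E)-3-[3,5-dimethoxy-4-(methylsulfonyloxy)phenyl]prop-2-enoate
Conditions: Ph3P=CHCO2Et, toluene, 80 °C
Reagents that add atoms: ethyl (triphenylphosphoranylidene)acetate, CCOC(=O)C=P(c1ccccc1)(c1ccccc1)c1ccccc1
Why: Wittig olefination with a stabilised ylide, which is E-selective with aromatic aldehydes and needs no added base, so the aryl mesylate is not exposed to one.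

Step 6
Reactants: 9 ethyl (E)-3-[3,5-dimethoxy-4-(methylsulfonyloxy)phenyl]prop-2-enoate
Product: 10 4-[(E)-3-hydroxyprop-1-enyl]-2,6-dimethoxyphenyl methanesulfonate
Conditions: iBu2AlH (2.3 equiv), CH2Cl2, −78 °C
Reagents that add atoms: none
Why: 1,2-Reduction of an α,β-unsaturated ester to the allylic alcohol by an aluminium hydride at low temperature; the aryl sulfonate should be inert to the hydride at −78 °C.

Step 7
Reactants: 10 4-[(E)-3-hydroxyprop-1-enyl]-2,6-dimethoxyphenyl methanesulfonate
Product: 11 4-[(2S,3S)-3-(hydroxymethyl)oxiran-2-yl]-2,6-dimethoxyphenyl methanesulfonate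
Conditions: Ti(OiPr)4 (10 mol%), L-(+)-diisopropyl tartrate (14 mol%), tBuOOH, 4 Å MS, CH2Cl2, −20 °C
Reagents that add atoms: tert-butyl hydroperoxide, CC(C)(C)OO
Why: Sharpless asymmetric epoxidation; the L-(+)-tartrate complex delivers oxygen to the face of the E-allylic alcohol that gives the (2S,3S)-epoxy alcohol, and both stereocentres of the target originate here. The sulfonyloxy group keeps the aryl ring electron-poor enough for the benzylic epoxide to survive.

Step 8
Reactants: 11 4-[(2S,3S)-3-(hydroxymethyl)oxiran-2-yl]-2,6-dimethoxyphenyl methanesulfonate; 6 3-[2-(3-benzyloxyphenyl)ethyl]-5-methoxyphenol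
Product: 12 (2S,3R)-3-{3-[2-(3-benzyloxyphenyl)ethyl]-5-methoxyphenoxy}-3-[3,5-dimethoxy-4-(methylsulfonyloxy)phenyl]propane-1,2-diol
Conditions: Ti(OiPr)4 (1.5 equiv), toluene, 25 → 50 °C
Reagents that add atoms: none
Why: Ti(OiPr)4-mediated opening of a 2,3-epoxy alcohol: the substrate binds titanium through its alkoxide and epoxide oxygen, and the titanium-bound aryloxide attacks C3, which is benzylic and remote from the electron-withdrawing C1 oxygen. The SN2 attack inverts C3 (S to R) while C2 keeps its oxygen, and the deactivated ring disfavours an ionising pathway.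

Step 9
Reactants: 12 (2S,3R)-3-{3-[2-(3-benzyloxyphenyl)ethyl]-5-methoxyphenoxy}-3-[3,5-dimethoxy-4-(methylsulfonyloxy)phenyl]propane-1,2-diol
Product: 14 4-[(R)-{3-[2-(3-benzyloxyphenyl)ethyl]-5-methoxyphenoxy}[(2S)-oxiran-2-yl]methyl]-2,6-dimethoxyphenyl methanesulfonate, via primary tosylate 13 (not isolated)
Conditions: TsCl, Et3N, Bu2SnO (2 mol%), CH2Cl2, 0 → 25 °C; then K2CO3, MeOH, 0 → 25 °C
Reagents that add atoms: p-toluenesulfonyl chloride, Cc1ccc(cc1)S(=O)(=O)Cl (its sulfonyl group is carried by 13 and is lost again on closure to 14)
Why: Tin-catalysed selective sulfonylation of the primary hydroxyl of a terminal 1,2-diol, then intramolecular Williamson closure (3-exo-tet) by the secondary alkoxide. The secondary C–O bond is not broken, so that carbon keeps its configuration and becomes the oxirane stereocentre.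

Step 10
Reactants: 14 4-[(R)-{3-[2-(3-benzyloxyphenyl)ethyl]-5-methoxyphenoxy}[(2S)-oxiran-2-yl]methyl]-2,6-dimethoxyphenyl methanesulfonate
Product: 15 4-{(2R,3S)-5-[2-(3-benzyloxyphenyl)ethyl]-3-hydroxy-7-methoxy-3,4-dihydro-2H-chromen-2-yl}-2,6-dimethoxyphenyl methanesulfonate
Conditions: Sc(OTf)3 (5 mol%), (CF3)2CHOH, 0.02 M, 0 → 25 °C
Reagents that add atoms: none
Why: Intramolecular Friedel–Crafts alkylation of an arene by an epoxide, the known cyclisation of aryl glycidyl ethers to chroman-3-ols, applied here to a glycidyl ether that carries the ring B aryl group on its carbinol carbon. Sc(OTf)3 and the strongly hydrogen-bonding solvent polarise the oxirane; the ring A carbon ortho to the ether oxygen and para to the methoxy group attacks the CH2 carbon from the rear, and loss of a proton from the arenium ion restores ring A. Ring C closes in the 6-endo mode (both oxirane carbons become ring atoms) and not in the 5-exo mode, because the internal oxirane carbon is secondary, hindered by its diaryl-substituted neighbour and inductively deactivated by the C2 oxygen, while the CH2 carbon is open to backside attack. No stereocentre is created: the C3–O bond is never broken, so C3 keeps the S configuration and appears as the free hydroxyl, and C2 is a spectator, so the trans relationship and the absolute configuration are those of 14. The second selectivity, C4a over C8, rests on ring A itself: C4a is para to the methoxy group and ortho to the alkyl chain, whereas C8 lies between two oxygen substituents, the position that ethers of 5-alkylresorcinols use least in kinetically controlled alkylations. The mesylate makes ring B a poor cation-stabilising group, so the benzylic C2–O1 bond should not ionise under the Lewis acid, and the benzyl ether and the mesylate are inert to these conditions. High dilution keeps alkylation by a second molecule in check.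

Step 11
Reactants: 15 4-{(2R,3S)-5-[2-(3-benzyloxyphenyl)ethyl]-3-hydroxy-7-methoxy-3,4-dihydro-2H-chromen-2-yl}-2,6-dimethoxyphenyl methanesulfonate
Product: 16 (2R,3S)-5-[2-(3-benzyloxyphenyl)ethyl]-2-(4-hydroxy-3,5-dimethoxyphenyl)-7-methoxy-3,4-dihydro-2H-chromen-3-ol
Conditions: LiN(iPr)2 (4 equiv), THF, −78 °C; AcOH, −78 °C
Reagents that add atoms: none
Why: Amide-base cleavage of an aryl methanesulfonate: the base removes a proton of the mesyl methyl group, sulfene is expelled and trapped by the amide, and the lithium phenoxide is protonated before warming; one equivalent of base is taken up by the C3 hydroxyl. The cold aprotic medium is chosen because a warm basic solution of the phenoxide para to C2 could open ring C at C2–O1 and epimerise C2; the benzyl ether is untouched.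

Step 12
Reactants: 16 (2R,3S)-5-[2-(3-benzyloxyphenyl)ethyl]-2-(4-hydroxy-3,5-dimethoxyphenyl)-7-methoxy-3,4-dihydro-2H-chromen-3-ol
Product: 17 (2R,3S)-2-(4-hydroxy-3,5-dimethoxyphenyl)-5-[2-(3-hydroxyphenyl)ethyl]-7-methoxy-3,4-dihydro-2H-chromen-3-ol (CNP0118545.1)
Conditions: H2 (1 atm), Pd/C (10 wt%), EtOAc/MeOH, 25 °C
Reagents that add atoms: none
Why: Hydrogenolysis of an aryl benzyl ether under neutral conditions; the unhindered primary benzyl ether should be cleaved well before the cyclic, secondary C2–O1 benzylic ether, as in the usual final debenzylation of flavan-3-ols. No stereocentre is touched.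

## Compound list

1 | 3-(benzyloxy)benzyl bromide | BrCc1cccc(OCc2ccccc2)c1 | starting material
2 | [3-(benzyloxy)benzyl]triphenylphosphonium bromide | [Br-].c1ccc(cc1)[P+](Cc1cccc(OCc2ccccc2)c1)(c1ccccc1)c1ccccc1 | intermediate
3 | 3-hydroxy-5-methoxybenzaldehyde | COc1cc(O)cc(C=O)c1 | starting material
4 | [3-(benzyloxy)benzylidene]triphenylphosphorane (ylide, not isolated) | c1ccc(cc1)P(=Cc1cccc(OCc2ccccc2)c1)(c1ccccc1)c1ccccc1 | intermediate
5 | 3-[2-(3-benzyloxyphenyl)ethenyl]-5-methoxyphenol (E/Z mixture, alkene geometry not specified) | COc1cc(O)cc(C=Cc2cccc(OCc3ccccc3)c2)c1 | intermediate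
6 | 3-[2-(3-benzyloxyphenyl)ethyl]-5-methoxyphenol | COc1cc(O)cc(CCc2cccc(OCc3ccccc3)c2)c1 | intermediate
7 | syringaldehyde (4-hydroxy-3,5-dimethoxybenzaldehyde) | COc1cc(C=O)cc(OC)c1O | starting material
8 | 4-formyl-2,6-dimethoxyphenyl methanesulfonate | COc1cc(C=O)cc(OC)c1OS(C)(=O)=O | intermediate
9 | ethyl (E)-3-[3,5-dimethoxy-4-(methylsulfonyloxy)phenyl]prop-2-enoate | CCOC(=O)/C=C/c1cc(OC)c(OS(C)(=O)=O)c(OC)c1 | intermediate
10 | 4-[(E)-3-hydroxyprop-1-enyl]-2,6-dimethoxyphenyl methanesulfonate | OC/C=C/c1cc(OC)c(OS(C)(=O)=O)c(OC)c1 | intermediate
11 | 4-[(2S,3S)-3-(hydroxymethyl)oxiran-2-yl]-2,6-dimethoxyphenyl methanesulfonate | OC[C@@H]1O[C@H]1c1cc(OC)c(OS(C)(=O)=O)c(OC)c1 | intermediate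
12 | (2S,3R)-3-{3-[2-(3-benzyloxyphenyl)ethyl]-5-methoxyphenoxy}-3-[3,5-dimethoxy-4-(methylsulfonyloxy)phenyl]propane-1,2-diol | COc1cc(CCc2cccc(OCc3ccccc3)c2)cc(O[C@H](c2cc(OC)c(OS(C)(=O)=O)c(OC)c2)[C@@H](O)CO)c1 | intermediate
13 | (2S,3R)-3-{3-[2-(3-benzyloxyphenyl)ethyl]-5-methoxyphenoxy}-3-[3,5-dimethoxy-4-(methylsulfonyloxy)phenyl]-2-hydroxypropyl 4-methylbenzenesulfonate (not isolated) | COc1cc(CCc2cccc(OCc3ccccc3)c2)cc(O[C@H](c2cc(OC)c(OS(C)(=O)=O)c(OC)c2)[C@@H](O)COS(=O)(=O)c2ccc(C)cc2)c1 | intermediate
14 | 4-[(R)-{3-[2-(3-benzyloxyphenyl)ethyl]-5-methoxyphenoxy}[(2S)-oxiran-2-yl]methyl]-2,6-dimethoxyphenyl methanesulfonate | COc1cc(CCc2cccc(OCc3ccccc3)c2)cc(O[C@H](c2cc(OC)c(OS(C)(=O)=O)c(OC)c2)[C@@H]2CO2)c1 | intermediate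
15 | 4-{(2R,3S)-5-[2-(3-benzyloxyphenyl)ethyl]-3-hydroxy-7-methoxy-3,4-dihydro-2H-chromen-2-yl}-2,6-dimethoxyphenyl methanesulfonate | COc1cc(CCc2cccc(OCc3ccccc3)c2)c2c(c1)O[C@H](c1cc(OC)c(OS(C)(=O)=O)c(OC)c1)[C@@H](O)C2 | intermediate
16 | (2R,3S)-5-[2-(3-benzyloxyphenyl)ethyl]-2-(4-hydroxy-3,5-dimethoxyphenyl)-7-methoxy-3,4-dihydro-2H-chromen-3-ol | COc1cc(CCc2cccc(OCc3ccccc3)c2)c2c(c1)O[C@H](c1cc(OC)c(O)c(OC)c1)[C@@H](O)C2 | intermediate
17 | (2R,3S)-2-(4-hydroxy-3,5-dimethoxyphenyl)-5-[2-(3-hydroxyphenyl)ethyl]-7-methoxy-3,4-dihydro-2H-chromen-3-ol (CNP0118545.1) | COc1cc(CCc2cccc(O)c2)c2c(c1)O[C@H](c1cc(OC)c(O)c(OC)c1)[C@@H](O)C2 | target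

## Step count and least certain steps

Total: 12 steps. Longest linear sequence: 9 steps (7 to 17, steps 4 to 12); the ring A/ring D branch (steps 1 to 3) joins at step 8.

**Step 10 (key step).** Two things are most likely to go wrong. The first is regiochemical leakage, with ring closure through C8 in place of C4a. The second is slow opening at the unactivated primary oxirane carbon, which leaves time for hydride-shift rearrangement of the epoxide or for alkylation of a second molecule.

The fallback changes the electrophile from an epoxide to an aldehyde. It sets out from diol 12 and returns at 15.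
- Diol 12 would be silylated on both hydroxyls (Et3SiCl, imidazole, DMF) to the (2S,3R)-bis(triethylsilyl) ether F1.
- Swern oxidation, which converts primary triethylsilyl ethers directly into aldehydes while secondary ones survive, would give the α-silyloxy aldehyde F2. The conditions are (COCl)2, DMSO, CH2Cl2, −78 °C, then iPr2NEt and quench below −30 °C, to limit β-elimination of the aryloxide.
- Intramolecular Friedel–Crafts hydroxyalkylation (BF3·OEt2, CH2Cl2, −78 °C), a 6-exo-trig closure with no five-ring alternative, would give the 3-O-triethylsilyl flavan-3,4-diol F3 as a mixture of C4 epimers.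
- Ionic reduction (Et3SiH, CF3CO2H, CH2Cl2, −20 → 0 °C) should remove the C4 hydroxyl, which is benzylic and activated by the para-methoxy and ortho-oxygen groups. The silyl ether falls in the acid and on work-up, giving 15.

The preference between C4a and C8 is inherent to ring A and would be the same in this variant.

**Step 8.** The likely failures are transfer of isopropoxide from titanium in competition with the aryloxide, or sluggish attack on a benzylic carbon that the sulfonate has made electron-poor, with some attack at C2.

The fallback replaces Lewis-acid template delivery by an anionic SN2 opening on a protected epoxide. It sets out from 11 and returns at 12.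
- Epoxy alcohol 11 would be silylated (tBuMe2SiCl, imidazole, CH2Cl2) to the (2S,3S)-silyl ether F4, which can undergo neither epoxide migration nor chelation.
- The caesium phenoxide of 6 (Cs2CO3, DMF, 60 °C) should open F4 at the benzylic carbon with inversion to the (2S,3R)-aryloxy alcohol F5. Any silyl migration between the two oxygens is harmless.
- Bu4NF buffered with AcOH in THF at 0 °C then gives 12.

**Step 11.** Once the phenoxide para to C2 exists, ring C can open at C2–O1 and reclose, epimerising C2, if the mixture warms before the quench; cleavage may also be incomplete at −78 °C.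

The fallback avoids any phenoxide in base by carrying the ring B oxygen as a benzylsulfonate that falls under hydrogenolysis. It sets out from 7 and returns at 17.
- Syringaldehyde 7 would be sulfonylated with phenylmethanesulfonyl chloride (Et3N, CH2Cl2, 0 °C) to 4-formyl-2,6-dimethoxyphenyl phenylmethanesulfonate F6.
- The operations of steps 5 to 10 would then give in turn the ethyl (E)-cinnamate F7, the (E)-allylic alcohol F8, the (2S,3S)-epoxy alcohol F9, the (2S,3R)-aryloxy diol F10 (from F9 and phenol 6), its primary tosylate F11, the oxiranyl aryl ether F12 and the (2R,3S)-flavan-3-ol benzylsulfonate F13.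
- F11 would be closed with one equivalent of NaH in THF at 0 °C and not with carbonate in methanol, because the benzylic sulfonyl protons are acidic.
- One hydrogenolysis (H2, Pd/C, EtOAc/MeOH) should then remove the benzylsulfonyl group, lost as toluene and sulfur dioxide, together with the benzyl ether, and give 17 under neutral conditions.

**Step 12.** The risk is over-reduction: hydrogenolytic cleavage of the C2–O1 bond, now para to a free phenol, in competition with removal of the benzyl group.

The fallback removes the benzyl group without hydrogen and while ring B is still deactivated. It sets out from 15 and returns at 17.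
- BCl3 with pentamethylbenzene as cation scavenger (CH2Cl2, −78 °C) would cleave the aryl benzyl ether of 15 to the ring D phenol F14, with the mesylate still in place.
- LiN(iPr)2 (5 equiv, THF, −78 °C, AcOH quench) would then cleave the mesylate as in step 11 and give 17.

## Further compounds

F1 | step 10 | (2S,3R)-bis(triethylsilyl) ether of diol 12 | COc1cc(CCc2cccc(OCc3ccccc3)c2)cc(O[C@H](c2cc(OC)c(OS(C)(=O)=O)c(OC)c2)[C@@H](O[Si](CC)(CC)CC)CO[Si](CC)(CC)CC)c1
F2 | step 10 | (2R,3R)-3-{3-[2-(3-benzyloxyphenyl)ethyl]-5-methoxyphenoxy}-3-[3,5-dimethoxy-4-(methylsulfonyloxy)phenyl]-2-(triethylsilyloxy)propanal (spatial arrangement as in 12) | COc1cc(CCc2cccc(OCc3ccccc3)c2)cc(O[C@H](c2cc(OC)c(OS(C)(=O)=O)c(OC)c2)[C@@H](O[Si](CC)(CC)CC)C=O)c1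
F3 | step 10 | 3-O-triethylsilyl flavan-3,4-diol corresponding to 15 (C4 epimers, C2 and C3 as in 15) | COc1cc(CCc2cccc(OCc3ccccc3)c2)c2c(c1)O[C@H](c1cc(OC)c(OS(C)(=O)=O)c(OC)c1)[C@@H](O[Si](CC)(CC)CC)C2O
F4 | step 8 | tert-butyldimethylsilyl ether of (2S,3S)-epoxy alcohol 11 | CC(C)(C)[Si](C)(C)OC[C@@H]1O[C@H]1c1cc(OC)c(OS(C)(=O)=O)c(OC)c1
F5 | step 8 | 1-O-tert-butyldimethylsilyl ether of (2S,3R)-diol 12 | COc1cc(CCc2cccc(OCc3ccccc3)c2)cc(O[C@H](c2cc(OC)c(OS(C)(=O)=O)c(OC)c2)[C@@H](O)CO[Si](C)(C)C(C)(C)C)c1
F6 | step 11 | 4-formyl-2,6-dimethoxyphenyl phenylmethanesulfonate | COc1cc(C=O)cc(OC)c1OS(=O)(=O)Cc1ccccc1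
F7 | step 11 | ethyl (E)-3-[4-(benzylsulfonyloxy)-3,5-dimethoxyphenyl]prop-2-enoate | CCOC(=O)/C=C/c1cc(OC)c(OS(=O)(=O)Cc2ccccc2)c(OC)c1
F8 | step 11 | 4-[(E)-3-hydroxyprop-1-enyl]-2,6-dimethoxyphenyl phenylmethanesulfonate | OC/C=C/c1cc(OC)c(OS(=O)(=O)Cc2ccccc2)c(OC)c1
F9 | step 11 | 4-[(2S,3S)-3-(hydroxymethyl)oxiran-2-yl]-2,6-dimethoxyphenyl phenylmethanesulfonate | OC[C@@H]1O[C@H]1c1cc(OC)c(OS(=O)(=O)Cc2ccccc2)c(OC)c1
F10 | step 11 | (2S,3R)-aryloxy diol, benzylsulfonate analogue of 12 | COc1cc(CCc2cccc(OCc3ccccc3)c2)cc(O[C@H](c2cc(OC)c(OS(=O)(=O)Cc3ccccc3)c(OC)c2)[C@@H](O)CO)c1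
F11 | step 11 | primary tosylate, benzylsulfonate analogue of 13 | COc1cc(CCc2cccc(OCc3ccccc3)c2)cc(O[C@H](c2cc(OC)c(OS(=O)(=O)Cc3ccccc3)c(OC)c2)[C@@H](O)COS(=O)(=O)c2ccc(C)cc2)c1
F12 | step 11 | oxiranyl aryl ether, benzylsulfonate analogue of 14 | COc1cc(CCc2cccc(OCc3ccccc3)c2)cc(O[C@H](c2cc(OC)c(OS(=O)(=O)Cc3ccccc3)c(OC)c2)[C@@H]2CO2)c1
F13 | step 11 | (2R,3S)-flavan-3-ol, benzylsulfonate analogue of 15 | COc1cc(CCc2cccc(OCc3ccccc3)c2)c2c(c1)O[C@H](c1cc(OC)c(OS(=O)(=O)Cc3ccccc3)c(OC)c1)[C@@H](O)C2
F14 | step 12 | 4-{(2R,3S)-3-hydroxy-5-[2-(3-hydroxyphenyl)ethyl]-7-methoxy-3,4-dihydro-2H-chromen-2-yl}-2,6-dimethoxyphenyl methanesulfonate | COc1cc(CCc2cccc(O)c2)c2c(c1)O[C@H](c1cc(OC)c(OS(C)(=O)=O)c(OC)c1)[C@@H](O)C2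
A1 | alternative 1 | 7-hydroxy-2,2-dimethyl-5-[2-(3-benzyloxyphenyl)ethyl]-4H-1,3-benzodioxin-4-one (resorcylate acetonide) | CC1(C)OC(=O)c2c(CCc3cccc(OCc4ccccc4)c3)cc(O)cc2O1
A2 | alternative 1 | 6-[6-(3-benzyloxyphenyl)-2,4-dioxohexyl]-2,2-dimethyl-4H-1,3-dioxin-4-one (diketo-dioxinone) | CC1(C)OC(=O)C=C(CC(=O)CC(=O)CCc2cccc(OCc3ccccc3)c2)O1
A3 | alternative 2 | trans-2-(4-hydroxy-3,5-dimethoxyphenyl)-3-(pinacolboryl)-5-[2-(3-benzyloxyphenyl)ethyl]-7-methoxychroman, (2S,3S) by the sequence rules, spatially as in 17 | COc1cc(CCc2cccc(OCc3ccccc3)c2)c2c(c1)O[C@H](c1cc(OC)c(O)c(OC)c1)[C@@H](B1OC(C)(C)C(C)(C)O1)C2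
A4 | alternative 2 | 3-[2-(3-benzyloxyphenyl)ethyl]-2-(hydroxymethyl)-5-methoxyphenol (salicyl alcohol) | COc1cc(O)c(CO)c(CCc2cccc(OCc3ccccc3)c2)c1
A5 | alternative 2 | 2,6-dimethoxy-4-[(E)-2-(4,4,5,5-tetramethyl-1,3,2-dioxaborolan-2-yl)ethenyl]phenol (styrylboronate) | COc1cc(/C=C/B2OC(C)(C)C(C)(C)O2)cc(OC)c1O
A6 | alternative 2 | 5-[2-(3-benzyloxyphenyl)ethyl]-3-methoxy-6-methylidenecyclohexa-2,4-dien-1-one (ortho-quinone methide) | COC1=CC(=O)C(=C)C(CCc2cccc(OCc3ccccc3)c2)=C1
A7 | alternative 3 | (2R,3S)-2-(4-benzyloxy-3,5-dimethoxyphenyl)-5-[2-(3-benzyloxyphenyl)ethyl]-3-(tert-butyldimethylsilyloxy)-7-methoxychroman | COc1cc(CCc2cccc(OCc3ccccc3)c2)c2c(c1)O[C@H](c1cc(OC)c(OCc3ccccc3)c(OC)c1)[C@@H](O[Si](C)(C)C(C)(C)C)C2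
A8 | alternative 3 | 2-[(2S,3R)-3-(4-benzyloxy-3,5-dimethoxyphenyl)-2-(tert-butyldimethylsilyloxy)-3-hydroxypropyl]-3-[2-(3-benzyloxyphenyl)ethyl]-5-methoxyphenyl trifluoromethanesulfonate | O[C@H](c1cc(OC)c(OCc2ccccc2)c(OC)c1)[C@@H](O[Si](C)(C)C(C)(C)C)Cc1c(CCc2cccc(OCc3ccccc3)c2)cc(OC)cc1OS(=O)(=O)C(F)(F)F
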